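A direct plan would add 4-hydroxyphenylboronic acid A2 to 7-hydroxychromone A1 with a chiral cationic palladium catalyst to give (2S)-liquiritigenin A3, make the bis(1,1-dimethylallyl) ether A4, rearrange it thermally to glabrol A5 and hydroxylate ring B with IBX via ortho-quinone A6. Its weakest steps would be the double Claisen rearrangement, because the ring A ether could deliver prenyl to C6 as well as to C8; the late ortho-oxygenation, because the oxidant would face two phenols and two olefins and A6 could tautomerise through C2 and racemise it; and the conjugate addition, because the cationic catalyst would have to tolerate two free phenols.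

The new route disconnects ring A instead of ring C: cutting C4a–C5 and C8–C8a leads to an enantioenriched 2-aryl-5-sulfinyl-2,3-dihydropyran-4-one, in which ring C and C2 already exist (set by a catalytic hetero-Diels–Alder reaction of the ring B aldehyde), and a prenyl-bearing 1-amino-3-siloxydiene. The step exploits that O1 (on C8a) and the C7 hydroxyl are meta on ring A with C8 between them, the pattern such a diene must give with a β-alkoxy enone, so one cycloaddition–elimination sequence builds ring A with the C8 prenyl group placed by constitution. Ring B gets its prenyl group by cross-coupling at a bromide and its catechol from the starting aldehyde; Claisen rearrangement, late oxygenation and conjugate addition disappear.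

Key step: step 8

Remark: (S)-BINOL is assumed to direct the diene to the Si face of the aldehyde in step 2; should the sense prove opposite, (R)-BINOL would be used with nothing else changed. TBS = tert-butyldimethylsilyl, TBSO = tert-butyldimethylsilyloxy, prenyl = 3-methylbut-2-enyl.

Step 1
Reactants: 1 3-bromo-4,5-dihydroxybenzaldehyde
Product: 2 3-bromo-4,5-bis(tert-butyldimethylsilyloxy)benzaldehyde
Conditions: TBSCl (2.5 equiv), imidazole (5 equiv), DMF, rt
Reagents that add atoms: tert-butyldimethylsilyl chloride (TBSCl), CC(C)(C)[Si](C)(C)Cl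
Why: Imidazole-promoted silyl ether formation on both phenols, chosen because aryl silyl ethers should survive Lewis acid, palladium, peracid and dilute acid and can be removed at the end with fluoride under non-basic conditions.

Step 2
Reactants: 2 3-bromo-4,5-bis(TBSO)benzaldehyde; 3 (E)-1-methoxy-3-(trimethylsilyloxy)buta-1,3-diene (Danishefsky's diene)
Product: 5 (2S)-2-[3-bromo-4,5-bis(TBSO)phenyl]-2,3-dihydro-4H-pyran-4-one, via silyl aldol adduct 4 (not isolated)
Conditions: (S)-BINOL (20 mol%), Ti(OiPr)4 (10 mol%), 4 Å molecular sieves, Et2O, −20 °C; then CF3CO2H, CH2Cl2, 0 °C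
Reagents that add atoms: none
Why: Catalytic enantioselective hetero-Diels–Alder reaction that runs as a Mukaiyama aldol addition of the diene terminus to the titanium-bound aldehyde, followed by acid-induced ring closure with loss of methanol; the BINOL–titanium complex differentiates the aldehyde faces, Si-face attack sets C2 as S, and the carbinol C–O bond is not broken in the cyclisation.

Step 3
Reactants: 5 (2S)-2-[3-bromo-4,5-bis(TBSO)phenyl]-2,3-dihydro-4H-pyran-4-one
Product: 7 (2S)-2-[3-bromo-4,5-bis(TBSO)phenyl]-5-(phenylthio)-2,3-dihydro-4H-pyran-4-one, via chloro sulfide adduct 6 (not isolated)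
Conditions: PhSH, N-chlorosuccinimide, CH2Cl2, 0 °C (gives PhSCl); added to 5, CH2Cl2, −78 °C; pyridine, −78 °C to rt
Reagents that add atoms: thiophenol, Sc1ccccc1 (turned in the flask into benzenesulfenyl chloride, ClSc1ccccc1)
Why: Electrophilic α-sulfenylation of a vinylogous ester by addition–elimination, in which the sulfenyl chloride attacks the enol-ether-like C5, chloride caps the oxocarbenium ion at C6 and pyridine removes HCl to restore the enone; no isolated olefin is yet present to compete and C2 is not involved.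

Step 4
Reactants: 7 (2S)-2-[3-bromo-4,5-bis(TBSO)phenyl]-5-(phenylthio)-2,3-dihydro-4H-pyran-4-one
Product: 8 (2S)-2-[3,4-bis(TBSO)-5-prenylphenyl]-5-(phenylthio)-2,3-dihydro-4H-pyran-4-one
Conditions: tributyl(3-methylbut-2-enyl)stannane (1.3 equiv), Pd(PPh3)4 (5 mol%), PhMe, 100 °C
Reagents that add atoms: tributyl(3-methylbut-2-enyl)stannane, CCCC[Sn](CCCC)(CCCC)CC=C(C)C
Why: Stille cross-coupling of the aryl bromide, in which reductive elimination at the less hindered allyl terminus should give the linear prenyl arene at the carbon fixed by the bromide, under neutral conditions that leave the silyl ethers, the vinyl sulfide and C2 alone.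

Step 5
Reactants: 8 (2S)-2-[3,4-bis(TBSO)-5-prenylphenyl]-5-(phenylthio)-2,3-dihydro-4H-pyran-4-one
Product: 9 (2S)-2-[3,4-bis(TBSO)-5-prenylphenyl]-5-(phenylsulfinyl)-2,3-dihydro-4H-pyran-4-one (both configurations at sulfur)
Conditions: mCPBA (1.0 equiv), CH2Cl2, −78 °C
Reagents that add atoms: mCPBA (3-chloroperbenzoic acid), OOC(=O)c1cccc(Cl)c1
Why: Chemoselective sulfide-to-sulfoxide oxidation, since at −78 °C one equivalent of peracid should oxidise the aryl vinyl sulfide far faster than it epoxidises the trisubstituted olefin or the electron-poor enone; the sulfur stereocentre is of no consequence because the sulfinyl group is lost in step 8.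

Step 6
Reactants: 10 (E)-4-(dimethylamino)but-3-en-2-one
Product: 11 (E)-1-(dimethylamino)-7-methylocta-1,6-dien-3-one
Conditions: LiN(iPr)2 (1.05 equiv), THF, −78 °C; 1-bromo-3-methylbut-2-ene, −78 °C to 0 °C
Reagents that add atoms: 1-bromo-3-methylbut-2-ene (prenyl bromide), CC(C)=CCBr
Why: Kinetic α′-deprotonation of the vinylogous amide at its only enolisable position and SN2 alkylation of the lithium dienolate by the primary allylic bromide.

Step 7
Reactants: 11 (E)-1-(dimethylamino)-7-methylocta-1,6-dien-3-one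
Product: 12 (1E,3Z)-3-(tert-butyldimethylsilyloxy)-N,N,7-trimethylocta-1,3,6-trien-1-amine
Conditions: KN(SiMe3)2 (1.05 equiv), THF, −78 °C; TBSCl, −78 °C to rt
Reagents that add atoms: tert-butyldimethylsilyl chloride (TBSCl), CC(C)(C)[Si](C)(C)Cl
Why: O-Silylation of the potassium dienolate (1-amino-3-siloxydiene synthesis), expected to give mainly the Z enol ether, in which the substituted terminus points outward and stays reactive; either geometry would lead to the same arene.

Step 8
Reactants: 9 (2S)-2-[3,4-bis(TBSO)-5-prenylphenyl]-5-(phenylsulfinyl)-2,3-dihydro-4H-pyran-4-one; 12 (1E,3Z)-3-(tert-butyldimethylsilyloxy)-N,N,7-trimethylocta-1,3,6-trien-1-amine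
Product: 16 (2S)-2-[3,4-bis(TBSO)-5-prenylphenyl]-7-hydroxy-8-prenylchroman-4-one, via cycloadduct 13 (not isolated), via sulfinyl enone 14 (not isolated), via dienone 15 (not isolated)
Conditions: 12 (1.5 equiv), PhMe, −20 °C to rt; then 1 M HCl, THF, 0 °C; extraction; PhMe, 60 °C
Reagents that add atoms: none
Why: The strongly nucleophilic 1-amino-3-siloxydiene 12 should add across the C5=C6 bond of 9, which ketone and sulfinyl group together make a good acceptor, in a normal-demand Diels–Alder reaction; the closest known reactions are the benzannulations of α-sulfinyl enones and of chromones bearing an acceptor at C3 with 1-oxy- and 1-amino-3-siloxydienes. Ring A is closed by this intermolecular [4+2] cycloaddition onto the finished ring C, the prenyl-bearing diene terminus (future C8) bonding to the electrophilic C6 of the pyranone (future C8a) and the amino-bearing terminus (future C5) to the sulfinyl carbon (future C4a), an orientation fixed by the push–pull polarisation of both partners, so that the prenyl group must end up between O1 and the C7 oxygen. Cold dilute acid then hydrolyses the silyl enol ether and expels dimethylamine by β-elimination to give enone 14 while the sulfoxide is still in place, which leaves C8a–H, cis to sulfur because the addition is suprafacial, as the only hydrogen syn and β to sulfur. Thermal syn-elimination of benzenesulfenic acid therefore restores the C4a=C8a bond, and dienone 15 tautomerises to the phenol. No new stereocentre is kept: the four sp3 centres of 13 are erased on aromatisation, both sulfoxide epimers and both faces of 9 converge, and C2 from step 2 should be preserved because the cycloaddition runs without added base or Lewis acid and the amine is protonated as soon as it is set free. The step needs regioselectivity in the cycloaddition and the right order of the two eliminations; the first is secured by the polarisation named above and the second by the reactivity of the amino diene, which should allow cycloaddition below the temperature at which the sulfoxide eliminates.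

Step 9
Reactants: 16 (2S)-2-[3,4-bis(TBSO)-5-prenylphenyl]-7-hydroxy-8-prenylchroman-4-one
Product: 17 (2S)-2-[3,4-dihydroxy-5-(3-methylbut-2-enyl)phenyl]-7-hydroxy-8-(3-methylbut-2-enyl)chroman-4-one (target)
Conditions: HF·pyridine (excess), pyridine, THF, 0 °C to rt
Reagents that add atoms: none
Why: Fluoride-mediated cleavage of the two aryl silyl ethers under mildly acidic, non-basic conditions, which should avoid the retro-oxa-Michael opening that would racemise C2 of a 4′-hydroxyflavanone and should not protonate the prenyl olefins.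

## Compound list

1 | 3-bromo-4,5-dihydroxybenzaldehyde | O=Cc1cc(O)c(O)c(Br)c1 | starting material
2 | 3-bromo-4,5-bis(tert-butyldimethylsilyloxy)benzaldehyde | O=Cc1cc(Br)c(O[Si](C)(C)C(C)(C)C)c(O[Si](C)(C)C(C)(C)C)c1 | intermediate
3 | (E)-1-methoxy-3-(trimethylsilyloxy)buta-1,3-diene (Danishefsky's diene) | CO/C=C/C(=C)O[Si](C)(C)C | starting material
4 | (1E,5S)-5-[3-bromo-4,5-bis(tert-butyldimethylsilyloxy)phenyl]-1-methoxy-5-(trimethylsilyloxy)pent-1-en-3-one (silyl aldol adduct) | CO/C=C/C(=O)C[C@H](O[Si](C)(C)C)c1cc(Br)c(O[Si](C)(C)C(C)(C)C)c(O[Si](C)(C)C(C)(C)C)c1 | intermediate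
5 | (2S)-2-[3-bromo-4,5-bis(tert-butyldimethylsilyloxy)phenyl]-2,3-dihydro-4H-pyran-4-one | O=C1C[C@@H](c2cc(Br)c(O[Si](C)(C)C(C)(C)C)c(O[Si](C)(C)C(C)(C)C)c2)OC=C1 | intermediate
6 | (2S)-2-[3-bromo-4,5-bis(tert-butyldimethylsilyloxy)phenyl]-6-chloro-5-(phenylthio)tetrahydro-4H-pyran-4-one (C5 and C6 unassigned) | O=C1C[C@@H](c2cc(Br)c(O[Si](C)(C)C(C)(C)C)c(O[Si](C)(C)C(C)(C)C)c2)OC(Cl)C1Sc1ccccc1 | intermediate
7 | (2S)-2-[3-bromo-4,5-bis(tert-butyldimethylsilyloxy)phenyl]-5-(phenylthio)-2,3-dihydro-4H-pyran-4-one | O=C1C[C@@H](c2cc(Br)c(O[Si](C)(C)C(C)(C)C)c(O[Si](C)(C)C(C)(C)C)c2)OC=C1Sc1ccccc1 | intermediate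
8 | (2S)-2-[3,4-bis(tert-butyldimethylsilyloxy)-5-(3-methylbut-2-enyl)phenyl]-5-(phenylthio)-2,3-dihydro-4H-pyran-4-one | O=C1C[C@@H](c2cc(CC=C(C)C)c(O[Si](C)(C)C(C)(C)C)c(O[Si](C)(C)C(C)(C)C)c2)OC=C1Sc1ccccc1 | intermediate
9 | (2S)-2-[3,4-bis(tert-butyldimethylsilyloxy)-5-(3-methylbut-2-enyl)phenyl]-5-(phenylsulfinyl)-2,3-dihydro-4H-pyran-4-one (sulfur unassigned) | O=C1C[C@@H](c2cc(CC=C(C)C)c(O[Si](C)(C)C(C)(C)C)c(O[Si](C)(C)C(C)(C)C)c2)OC=C1S(=O)c1ccccc1 | intermediate
10 | (E)-4-(dimethylamino)but-3-en-2-one | CN(C)/C=C/C(C)=O | starting material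
11 | (E)-1-(dimethylamino)-7-methylocta-1,6-dien-3-one | CN(C)/C=C/C(=O)CCC=C(C)C | intermediate
12 | (1E,3Z)-3-(tert-butyldimethylsilyloxy)-N,N,7-trimethylocta-1,3,6-trien-1-amine | CN(C)/C=C/C(O[Si](C)(C)C(C)(C)C)=C/CC=C(C)C | intermediate
13 | cycloadduct: (2S)-2-[3,4-bis(tert-butyldimethylsilyloxy)-5-(3-methylbut-2-enyl)phenyl]-7-(tert-butyldimethylsilyloxy)-5-(dimethylamino)-8-(3-methylbut-2-enyl)-4a-(phenylsulfinyl)-2,3,4a,5,8,8a-hexahydro-4H-chromen-4-one (C4a, C5, C8, C8a and sulfur unassigned) | O=C1C[C@@H](c2cc(CC=C(C)C)c(O[Si](C)(C)C(C)(C)C)c(O[Si](C)(C)C(C)(C)C)c2)OC2C(CC=C(C)C)C(O[Si](C)(C)C(C)(C)C)=CC(N(C)C)C12S(=O)c1ccccc1 | intermediate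
14 | sulfinyl enone: (2S)-2-[3,4-bis(tert-butyldimethylsilyloxy)-5-(3-methylbut-2-enyl)phenyl]-8-(3-methylbut-2-enyl)-4a-(phenylsulfinyl)-2,3,8,8a-tetrahydro-4H-chromene-4,7(4aH)-dione (C4a, C8, C8a and sulfur unassigned) | O=C1C[C@@H](c2cc(CC=C(C)C)c(O[Si](C)(C)C(C)(C)C)c(O[Si](C)(C)C(C)(C)C)c2)OC2C(CC=C(C)C)C(=O)C=CC12S(=O)c1ccccc1 | intermediate
15 | dienone: (2S)-2-[3,4-bis(tert-butyldimethylsilyloxy)-5-(3-methylbut-2-enyl)phenyl]-8-(3-methylbut-2-enyl)-2,3-dihydro-4H-chromene-4,7(8H)-dione (C8 unassigned) | O=C1C[C@@H](c2cc(CC=C(C)C)c(O[Si](C)(C)C(C)(C)C)c(O[Si](C)(C)C(C)(C)C)c2)OC2=C1C=CC(=O)C2CC=C(C)C | intermediate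
16 | (2S)-2-[3,4-bis(tert-butyldimethylsilyloxy)-5-(3-methylbut-2-enyl)phenyl]-7-hydroxy-8-(3-methylbut-2-enyl)chroman-4-one | O=C1C[C@@H](c2cc(CC=C(C)C)c(O[Si](C)(C)C(C)(C)C)c(O[Si](C)(C)C(C)(C)C)c2)Oc2c1ccc(O)c2CC=C(C)C | intermediate
17 | (2S)-2-[3,4-dihydroxy-5-(3-methylbut-2-enyl)phenyl]-7-hydroxy-8-(3-methylbut-2-enyl)chroman-4-one | CC(C)=CCc1cc([C@@H]2CC(=O)c3ccc(O)c(CC=C(C)C)c3O2)cc(O)c1O | target

Total step count: 9. Longest linear sequence: 7 steps (steps 1, 2, 3, 4, 5, 8 and 9); steps 6 and 7 make the diene.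

Steps most likely to fail:

Step 8. The amino diene may add only in the Michael sense without closing the ring, or the sulfinyl group may leave toward C5 before dimethylamine is lost, which takes the material off the path to the arene. The fallback sets out from 9 and comes back at 17. It gives up the leaving group on the diene and supplies the last unsaturation with an oxidant. 7-Methylocta-1,6-dien-3-one F1 (from N-methoxy-N-methylacrylamide and 4-methylpent-3-enylmagnesium bromide) would be silylated (TBSOTf, Et3N, Et2O) to (Z)-3-(tert-butyldimethylsilyloxy)-7-methylocta-1,3,6-triene F2. With 9 in PhMe at 60–80 °C this should give the sulfinyl cycloadduct F3 and, by loss of benzenesulfenic acid in the same flask, the 5,8-dihydro compound F4; here elimination toward either neighbouring carbon leaves the ring one oxidation short of the arene. DDQ (1 equiv, PhH, rt) would then dehydrogenate it to the tris-silyl flavanone F5, which the conditions of step 9 would convert into 17.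

Step 3. The sulfenyl chloride may attack the silyloxy arene or chlorinate instead of sulfenylating, or the deactivated vinylogous ester may react too slowly. The fallback sets out from 5 and comes back at 7. Iodination at C5 by addition–elimination (I2, pyridine, CH2Cl2, rt) would give the iodo enone F6. Palladium-catalysed C–S coupling with thiophenol (Pd2(dba)3, Xantphos, iPr2NEt, dioxane, 50 °C) would then give 7; the alkenyl iodide should enter oxidative addition well before the aryl bromide.

Step 4. Allylic transposition at palladium may give the branched 1,1-dimethylallyl isomer beside the prenyl arene, or the sulfide may slow the catalyst until protodebromination competes. The fallback sets out from 7 and comes back at 8. Stille coupling with allyltributylstannane (Pd(PPh3)4, PhMe, 100 °C), for which transposition is degenerate, would give the allyl arene F7. Olefin cross-metathesis with 2-methylbut-2-ene (second-generation Grubbs catalyst, CH2Cl2, 40 °C) would then turn the allyl into the prenyl group.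

## Further compounds

F1 | step 8 | 7-methylocta-1,6-dien-3-one | C=CC(=O)CCC=C(C)C
F2 | step 8 | (Z)-3-(tert-butyldimethylsilyloxy)-7-methylocta-1,3,6-triene | C=C/C(O[Si](C)(C)C(C)(C)C)=C/CC=C(C)C
F3 | step 8 | (2S)-2-[3,4-bis(tert-butyldimethylsilyloxy)-5-(3-methylbut-2-enyl)phenyl]-7-(tert-butyldimethylsilyloxy)-8-(3-methylbut-2-enyl)-4a-(phenylsulfinyl)-2,3,4a,5,8,8a-hexahydro-4H-chromen-4-one (C4a, C8, C8a and sulfur unassigned) | O=C1C[C@@H](c2cc(CC=C(C)C)c(O[Si](C)(C)C(C)(C)C)c(O[Si](C)(C)C(C)(C)C)c2)OC2C(CC=C(C)C)C(O[Si](C)(C)C(C)(C)C)=CCC12S(=O)c1ccccc1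
F4 | step 8 | (2S)-2-[3,4-bis(tert-butyldimethylsilyloxy)-5-(3-methylbut-2-enyl)phenyl]-7-(tert-butyldimethylsilyloxy)-8-(3-methylbut-2-enyl)-2,3,5,8-tetrahydro-4H-chromen-4-one (C8 unassigned) | O=C1C[C@@H](c2cc(CC=C(C)C)c(O[Si](C)(C)C(C)(C)C)c(O[Si](C)(C)C(C)(C)C)c2)OC2=C1CC=C(O[Si](C)(C)C(C)(C)C)C2CC=C(C)C
F5 | step 8 | (2S)-2-[3,4-bis(tert-butyldimethylsilyloxy)-5-(3-methylbut-2-enyl)phenyl]-7-(tert-butyldimethylsilyloxy)-8-(3-methylbut-2-enyl)chroman-4-one | O=C1C[C@@H](c2cc(CC=C(C)C)c(O[Si](C)(C)C(C)(C)C)c(O[Si](C)(C)C(C)(C)C)c2)Oc2c1ccc(O[Si](C)(C)C(C)(C)C)c2CC=C(C)C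
F6 | step 3 | (2S)-2-[3-bromo-4,5-bis(tert-butyldimethylsilyloxy)phenyl]-5-iodo-2,3-dihydro-4H-pyran-4-one | O=C1C[C@@H](c2cc(Br)c(O[Si](C)(C)C(C)(C)C)c(O[Si](C)(C)C(C)(C)C)c2)OC=C1I
F7 | step 4 | (2S)-2-[3-allyl-4,5-bis(tert-butyldimethylsilyloxy)phenyl]-5-(phenylthio)-2,3-dihydro-4H-pyran-4-one | O=C1C[C@@H](c2cc(CC=C)c(O[Si](C)(C)C(C)(C)C)c(O[Si](C)(C)C(C)(C)C)c2)OC=C1Sc1ccccc1
A1 | direct plan | 7-hydroxy-4H-chromen-4-one (7-hydroxychromone) | O=c1ccoc2cc(O)ccc12
A2 | direct plan | 4-hydroxyphenylboronic acid | OB(O)c1ccc(O)cc1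
A3 | direct plan | (2S)-7-hydroxy-2-(4-hydroxyphenyl)chroman-4-one (liquiritigenin) | Oc1ccc([C@@H]2CC(=O)c3ccc(O)cc3O2)cc1
A4 | direct plan | (2S)-7-(2-methylbut-3-en-2-yloxy)-2-[4-(2-methylbut-3-en-2-yloxy)phenyl]chroman-4-one | C=CC(C)(C)Oc1ccc([C@@H]2CC(=O)c3ccc(OC(C)(C)C=C)cc3O2)cc1
A5 | direct plan | (2S)-7-hydroxy-2-[4-hydroxy-3-(3-methylbut-2-enyl)phenyl]-8-(3-methylbut-2-enyl)chroman-4-one (glabrol) | CC(C)=CCc1cc([C@@H]2CC(=O)c3ccc(O)c(CC=C(C)C)c3O2)ccc1O
A6 | direct plan | (2S)-7-hydroxy-8-(3-methylbut-2-enyl)-2-[5-(3-methylbut-2-enyl)-3,4-dioxocyclohexa-1,5-dien-1-yl]chroman-4-one (ortho-quinone) | CC(C)=CCC1=CC([C@@H]2CC(=O)c3ccc(O)c(CC=C(C)C)c3O2)=CC(=O)C1=O
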